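**Plan**

Numbering (germacrane): ten-membered ring C1–C10 (C3 ketone, C4 methyl, C6 senecioate, C10 methyl carbinol); lactone C7–C8(–O)–C12(=O)–C11; C13 is the acetoxymethyl carbon.
Feature used: the exocyclic C8=C9 bond joins the acetal-level lactone carbon C8 (shared by the butenolide and the ten-membered ring) to C9–H beside quaternary C10, so these two carbons can first be held on either side of one sulfur atom in an eleven-membered ring.
Cuts, in retrosynthetic order: the C13 and C6 esters and the C3 ketone (back to C3–OH); C8=C9 (SO2 extrusion from an eleven-membered α-acyloxy sulfone); C8–S (S,O-acetal from a γ-hydroxybutenolide and a C9 thiol); C9–S (opening of a C9–C10 epoxide); C6–C7 (4-lithiofuran plus γ-lactone); C3–C4 (crotylboration).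
Forward: the C9–C6 chain is built linearly from (R)-linalool, the furan is joined at C6 and oxidised to the hydroxybutenolide (first ring), the eleven-membered thia-ring is closed at C8–S, and sulfur is then extruded to leave the ten-membered carbocycle.
Stereochemistry: C10 from (R)-linalool (its C–O bond is never broken); C4 from a catalyst-controlled anti crotylboration (the C3 carbinol made with it is oxidised in the last step); C6 from a CBS reduction; the C8=C9 geometry from equilibration to the Z ylidene lactone.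

Key step: step 20

Assumption 1: the (S)-enantiomer of the phosphoric acid catalyst is taken to deliver the crotyl group to the Si face of aldehyde 5 (mirror image of the Re-face addition of the (R)-acid); if the sense is opposite, the (R)-acid is used.
Assumption 2: the target geometry at C8=C9 (C10 cis to the ring oxygen, trans to C7) is taken to be the more stable one in the ten-membered ring, as it is in simple γ-ylidene butenolides.
Abbreviations: TBS = tert-butyldimethylsilyl, TES = triethylsilyl.

**Route**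

Step 1
Reactants: 1 (R)-linalool
Product: 3 (R)-2-methylpentane-1,2,5-triol, via hydroxy dialdehyde 2 (not isolated)
Conditions: O3, CH2Cl2/MeOH, −78 °C; Me2S, −78 °C to rt; NaBH4, 0 °C
Reagents that add atoms: ozone, [O-][O+]=O
Why: Ozonolysis with reductive work-up cleaves both the trisubstituted and the vinyl double bond and borohydride reduces the two carbonyl groups, while the tertiary carbinol centre C10 is untouched and keeps the configuration of linalool.

Step 2
Reactants: 3 (R)-2-methylpentane-1,2,5-triol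
Product: 4 acetonide alcohol 3-[(4R)-2,2,4-trimethyl-1,3-dioxolan-4-yl]propan-1-ol
Conditions: 2,2-dimethoxypropane, pyridinium p-toluenesulfonate (cat.), acetone, rt
Reagents that add atoms: 2,2-dimethoxypropane, COC(C)(C)OC
Why: Acid-catalysed acetalisation under thermodynamic control closes the five-membered dioxolane on the 1,2-diol (C9 and C10 oxygens) and leaves the remote primary C3 hydroxyl free.

Step 3
Reactants: 4 acetonide alcohol
Product: 5 acetonide aldehyde 3-[(4R)-2,2,4-trimethyl-1,3-dioxolan-4-yl]propanal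
Conditions: (2,2,6,6-tetramethylpiperidin-1-yl)oxyl (TEMPO, cat.), PhI(OAc)2, CH2Cl2, rt
Reagents that add atoms: none
Why: Nitroxyl-catalysed (oxoammonium) oxidation of a primary alcohol stops at the aldehyde, and the acetic acid formed is too weak to open the acetonide.

Step 4
Reactants: 5 acetonide aldehyde; 6 (E)-crotylboronic acid pinacol ester
Product: 8 anti homoallylic alcohol (3R,4S)-4-methyl-1-[(4R)-2,2,4-trimethyl-1,3-dioxolan-4-yl]hex-5-en-3-ol, via borate ester 7 (not isolated)
Conditions: (S)-3,3′-bis(2,4,6-triisopropylphenyl)-1,1′-binaphthalene-2,2′-diyl hydrogen phosphate (5 mol %), toluene, −30 °C; aq. NaHCO3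
Reagents that add atoms: none
Why: Chiral Brønsted acid-catalysed crotylboration through a closed chair transition state, in which the E-crotyl reagent gives the anti adduct and the (S)-acid directs addition to the Si face of the aldehyde, sets C4 as S (and C3 as R, removed later by oxidation).

Step 5
Reactants: 8 anti homoallylic alcohol
Product: 10 1,4-diol (3S,4R)-3-methyl-6-[(4R)-2,2,4-trimethyl-1,3-dioxolan-4-yl]hexane-1,4-diol, via alkylborane 9 (not isolated)
Conditions: 9-BBN (2.5 equiv), THF, 0 °C to rt; NaOH, H2O2, 0 °C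
Reagents that add atoms: hydrogen peroxide, OO
Why: Anti-Markovnikov hydroboration–oxidation of the only alkene, with excess borane covering the free hydroxyl, creates no stereocentre.

Step 6
Reactants: 10 1,4-diol
Product: 13 trans-γ-lactone (4S,5R)-4-methyl-5-{2-[(4R)-2,2,4-trimethyl-1,3-dioxolan-4-yl]ethyl}oxolan-2-one, via hydroxy aldehyde 11 (not isolated), via lactol 12 (not isolated)
Conditions: (2,2,6,6-tetramethylpiperidin-1-yl)oxyl (TEMPO, 0.2 equiv), PhI(OAc)2 (2.5 equiv), CH2Cl2, rt
Reagents that add atoms: none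
Why: TEMPO-mediated oxidative lactonisation oxidises the primary alcohol selectively, the γ-hydroxy aldehyde closes to the lactol and this is oxidised again, which ties up the C3 oxygen and brings C6 to the acyl level while C4 (β to the carbonyl) cannot epimerise.

Step 7
Reactants: 14 furan-3-ylmethanol
Product: 15 furylmethyl TBS ether tert-butyl(furan-3-ylmethoxy)dimethylsilane
Conditions: TBSCl, imidazole, DMF, rt
Reagents that add atoms: tert-butyldimethylsilyl chloride, CC(C)(C)[Si](C)(C)Cl
Why: Standard silylation of a primary alcohol installs the silyl group that will migrate to carbon.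

Step 8
Reactants: 15 furylmethyl TBS ether
Product: 17 [2-(tert-butyldimethylsilyl)furan-3-yl]methanol, via 2-lithiofuran 16 (not isolated)
Conditions: n-BuLi, HMPA, THF, −78 to 0 °C; aq. NH4Cl
Reagents that add atoms: none
Why: Oxygen-directed lithiation at C2 of the furan followed by a retro-[1,4]-Brook (O to C) silyl migration, driven by formation of the lithium alkoxide, puts silicon on the α-carbon next to the hydroxymethyl group (the future C12).

Step 9
Reactants: 17 [2-(tert-butyldimethylsilyl)furan-3-yl]methanol; 13 trans-γ-lactone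
Product: 19 furyl keto diol, via furyl dianion 18 (not isolated)
Conditions: 17 (2.2 equiv), n-BuLi (4.3 equiv), DME, 0 °C; then 13, THF, −78 to −40 °C; aq. NH4Cl
Reagents that add atoms: none
Why: With C2 blocked by silicon the lithium alkoxide directs the second lithiation to C4 (directed metalation), and the aryllithium adds only once to the γ-lactone because the lithium lactolate survives at low temperature, which forms the C6–C7 bond and gives the ketone directly.

Step 10
Reactants: 19 furyl keto diol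
Product: 20 bis-TBS furyl ketone
Conditions: TBSOTf (2.4 equiv), 2,6-lutidine, CH2Cl2, −78 °C
Reagents that add atoms: tert-butyldimethylsilyl trifluoromethanesulfonate, CC(C)(C)[Si](C)(C)OS(=O)(=O)C(F)(F)F
Why: Silyl triflate silylation of the primary (C13) and secondary (C3) hydroxyls, which also draws the hemiketal forms of 19 into the open ketone, is run cold so that the acetonide is not attacked.

Step 11
Reactants: 20 bis-TBS furyl ketone
Product: 21 C9/C10 diol
Conditions: CeCl3·7H2O, oxalic acid (cat.), MeCN, rt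
Reagents that add atoms: none
Why: Mild Lewis acid-assisted hydrolysis of the terminal isopropylidene acetal, chosen because TBS ethers and the acyl-deactivated C-silyl furan are expected to survive it.

Step 12
Reactants: 21 C9/C10 diol
Product: 23 C9–C10 epoxide, via primary tosylate 22 (not isolated)
Conditions: TsCl, Et3N, Bu2SnO (2 mol %), CH2Cl2, 0 °C to rt; then K2CO3, MeOH, 0 °C to rt
Reagents that add atoms: none
Why: Tin-catalysed selective sulfonylation of the primary hydroxyl and intramolecular Williamson etherification (3-exo-tet) by the tertiary alkoxide give the epoxide with retention at C10, since its C–O bond is not broken.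

Step 13
Reactants: 23 C9–C10 epoxide
Product: 25 methyl disulfide, via thioacetate 24 (not isolated)
Conditions: AcSH, Et3N (cat.), THF, 40 °C; evaporate; NaOMe, MeSO2SMe, MeOH, 0 °C
Reagents that add atoms: thioacetic acid, CC(=O)S; S-methyl methanethiosulfonate, CS(=O)(=O)SC
Why: SN2 opening of the 2,2-disubstituted epoxide by thioacetate at the CH2 terminus (C9), then methanolysis of the thioester and capture of the thiolate by the thiosulfonate, stores the thiol as a mixed disulfide that tolerates borane, silyl triflate and singlet oxygen and can be released without acid or base.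

Step 14
Reactants: 25 methyl disulfide
Product: 26 (6R)-furyl carbinol
Conditions: (S)-2-methyl-CBS-oxazaborolidine [(3aS)-1-methyl-3,3-diphenyltetrahydro-1H,3H-pyrrolo[1,2-c][1,3,2]oxazaborole] (0.3 equiv), BH3·SMe2, THF, −30 °C; MeOH
Reagents that add atoms: none
Why: CBS reduction, in which the oxazaborolidine–borane complex treats the furyl group as the large substituent, should give the 6R carbinol with the (S)-catalyst by reagent control over the remote C4 centre.

Step 15
Reactants: 26 (6R)-furyl carbinol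
Product: 27 bis-TES ether
Conditions: TESOTf (2.5 equiv), 2,6-lutidine, CH2Cl2, −78 to 0 °C
Reagents that add atoms: triethylsilyl trifluoromethanesulfonate, CC[Si](CC)(CC)OS(=O)(=O)C(F)(F)F
Why: Silyl triflate silylation of the secondary (C6) and tertiary (C10) hydroxyls uses triethylsilyl so that the C6 group can later be removed while the C3 TBS ether stays.

Step 16
Reactants: 27 bis-TES ether
Product: 30 γ-hydroxybutenolide, via endoperoxide 28 (not isolated), via silyl ester 29 (not isolated)
Conditions: O2, visible light, 5,10,15,20-tetraphenylporphyrin (cat.), CH2Cl2, −78 °C; then H2O, rt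
Reagents that add atoms: dioxygen (as singlet oxygen), O=O
Why: [4+2] cycloaddition of singlet oxygen to the furan and silyl migration from carbon to the peroxide oxygen (silylfuran photooxygenation) make the silicon-bearing carbon the lactone carbonyl C12 and C8 the hemiacetal carbon regiospecifically, the dialkyl disulfide reacting far more slowly with singlet oxygen than the electron-rich furan.

Step 17
Reactants: 30 γ-hydroxybutenolide
Product: 31 thiol
Conditions: PBu3, THF/H2O (10:1), 0 °C
Reagents that add atoms: none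
Why: Phosphine reduction of the disulfide in wet THF frees the thiol under neutral conditions that do not open the base-sensitive hydroxybutenolide, and the methanethiol formed is removed by evaporation.

Step 18
Reactants: 31 thiol
Product: 32 eleven-membered cyclic sulfide
Conditions: 10-camphorsulfonic acid (0.2 equiv), 4 Å molecular sieves, CH2Cl2 (0.5 mM), 30 °C
Reagents that add atoms: none
Why: Acid-catalysed substitution of the pseudo-acid hydroxyl by the thiol through the acyloxycarbenium ion (S,O-acetal formation) is reversible, so at high dilution the eleven-membered monomer with its long C–S bonds should be selected over oligomers, conjugate addition being blocked by the fully substituted β-carbon and the configuration at C8 being irrelevant.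

Step 19
Reactants: 32 eleven-membered cyclic sulfide
Product: 34 eleven-membered cyclic sulfone, via sulfoxide 33 (not isolated)
Conditions: mCPBA (2.5 equiv), NaHCO3, CH2Cl2, 0 °C to rt
Reagents that add atoms: 3-chloroperoxybenzoic acid, OOC(=O)c1cccc(Cl)c1
Why: Peracid oxidation takes the sulfide through the sulfoxide to the sulfone, and the electron-poor tetrasubstituted butenolide alkene is not epoxidised.

Step 20
Reactants: 34 eleven-membered cyclic sulfone
Product: 38 protected (Z)-ylidene butenolide, via chloro sulfone 35 (not isolated), via episulfone 36 (not isolated), via E isomer 37 (not isolated)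
Conditions: KOtBu (1.05 equiv), THF, −78 °C; C2Cl6 (1.1 equiv); KOtBu (2 equiv), −78 to −20 °C; aq. NH4Cl; then I2 (5 mol %), CH2Cl2, daylight, rt
Reagents that add atoms: none
Why: Proposed new method: tert-butoxide removes the C8 proton (α to the sulfone and γ of the butenolide, giving a 2-oxidofuran), hexachloroethane chlorinates this anion at C8, and a second deprotonation at C9 lets the carbanion displace chloride in a 1,3-fashion to episulfone 36, which loses SO2 in a cheletropic step and leaves the C8–C9 σ and π bonds. The closest known reactions are the Ramberg–Bäcklund conversion of S-glycoside dioxides (α-alkoxy sulfones) into exocyclic enol ethers and the ring contraction of cyclic sulfones to medium-ring alkenes; a lactone acetal carbon in an eleven-to-ten contraction is an extrapolation from both. The ten-membered carbocycle arises by 3-exo-tet closure of C9 onto C8 inside the thia-ring, so no medium-ring transition state is needed and the ring strain is paid for by the irreversible loss of SO2. No stereocentre is created, and since the extrusion does not fix the alkene geometry (both episulfones can form, giving some E isomer 37), the crude product is equilibrated with iodine and light to the Z isomer in which C10 avoids C7. The step needs halogenation at C8 and not at C9, which the much greater acidity of the C8–H secures; it needs ring closure faster than loss of the C10 oxygen from the C9 carbanion, which is favoured because the chloride sits on an acetal carbon and the oxygen is a silyl ether that cannot undergo retro-aldol cleavage; and it needs no base-labile or enolisable groups, which is met because every hydroxyl is a silyl ether and C3 is at the alcohol level, so C4 cannot epimerise.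

Step 21
Reactants: 38 protected (Z)-ylidene butenolide
Product: 39 C6/C13 diol
Conditions: HF·pyridine, pyridine, THF, 0 °C
Reagents that add atoms: none
Why: Buffered fluoride desilylation should remove the primary TBS ether (C13) and the secondary triethylsilyl ether (C6) well before the secondary TBS ether at C3 and the tertiary triethylsilyl ether at C10 (graded lability of silyl ethers), and partial loss of the C10 group would be harmless because a tertiary alcohol is not acylated in the next two steps.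

Step 22
Reactants: 39 C6/C13 diol
Product: 40 C13 acetate
Conditions: AcCl (1.1 equiv), 2,4,6-collidine, CH2Cl2, −78 °C
Reagents that add atoms: acetyl chloride, CC(=O)Cl
Why: Acylation with acetyl chloride and a hindered pyridine base at low temperature is selective for the primary hydroxyl over the hindered secondary C6 hydroxyl.

Step 23
Reactants: 40 C13 acetate
Product: 41 C6 senecioate
Conditions: 3-methylbut-2-enoic acid, 2,4,6-trichlorobenzoyl chloride, Et3N, THF, rt; then 40, 4-(dimethylamino)pyridine, toluene, rt to 40 °C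
Reagents that add atoms: 3-methylbut-2-enoic acid, CC(C)=CC(=O)O
Why: Yamaguchi esterification through the mixed anhydride and the acylpyridinium ion acylates the hindered C6 hydroxyl with retention at C6 and avoids the ketene pathway that deconjugates senecioyl chloride.

Step 24
Reactants: 41 C6 senecioate
Product: 42 C3/C10 diol
Conditions: HF·pyridine (excess), THF, 0 °C to rt
Reagents that add atoms: none
Why: Prolonged fluoride desilylation removes the remaining secondary TBS and tertiary triethylsilyl ethers, the esters and the enol lactone being stable to buffered HF.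

Step 25
Reactants: 42 C3/C10 diol
Product: 43 target CNP0186726.1
Conditions: Dess–Martin periodinane, NaHCO3, CH2Cl2, 0 °C
Reagents that add atoms: none
Why: Buffered Dess–Martin oxidation of the only secondary alcohol should give the C3 ketone without epimerising the adjacent C4 centre or touching the tertiary C10 hydroxyl.

**Compound list**

In the names, Ar = 5-(tert-butyldimethylsilyl)-4-{[(tert-butyldimethylsilyl)oxy]methyl}furan-3-yl; locants C1–C13 follow the germacrane numbering above.

1 | (R)-linalool, (3R)-3,7-dimethylocta-1,6-dien-3-ol | C=C[C@](C)(O)CCC=C(C)C | starting material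
2 | (2R)-2-hydroxy-2-methylpentanedial (not isolated) | O=C[C@](C)(O)CCC=O | intermediate
3 | (2R)-2-methylpentane-1,2,5-triol | OC[C@](C)(O)CCCO | intermediate
4 | 3-[(4R)-2,2,4-trimethyl-1,3-dioxolan-4-yl]propan-1-ol | CC1(C)OC[C@@](C)(CCCO)O1 | intermediate
5 | 3-[(4R)-2,2,4-trimethyl-1,3-dioxolan-4-yl]propanal | CC1(C)OC[C@@](C)(CCC=O)O1 | intermediate
6 | (E)-crotylboronic acid pinacol ester | C/C=C/CB1OC(C)(C)C(C)(C)O1 | starting material
7 | pinacol borate ester of 8 at the C3 oxygen (not isolated) | CC1(C)OC[C@@](C)(CC[C@@H](OB2OC(C)(C)C(C)(C)O2)[C@@H](C)C=C)O1 | intermediate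
8 | (3R,4S)-4-methyl-1-[(4R)-2,2,4-trimethyl-1,3-dioxolan-4-yl]hex-5-en-3-ol | CC1(C)OC[C@@](C)(CC[C@@H](O)[C@@H](C)C=C)O1 | intermediate
9 | 9-BBN adduct of 8, B-alkyl at C6 and B-alkoxy at the C3 oxygen (not isolated) | CC1(C)OC[C@@](C)(CC[C@@H](OB2C3CCCC2CCC3)[C@@H](C)CCB2C3CCCC2CCC3)O1 | intermediate
10 | (3S,4R)-3-methyl-6-[(4R)-2,2,4-trimethyl-1,3-dioxolan-4-yl]hexane-1,4-diol | CC1(C)OC[C@@](C)(CC[C@@H](O)[C@@H](C)CCO)O1 | intermediate
11 | (3S,4R)-4-hydroxy-3-methyl-6-[(4R)-2,2,4-trimethyl-1,3-dioxolan-4-yl]hexanal (not isolated) | CC1(C)OC[C@@](C)(CC[C@@H](O)[C@@H](C)CC=O)O1 | intermediate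
12 | (4S,5R)-4-methyl-5-{2-[(4R)-2,2,4-trimethyl-1,3-dioxolan-4-yl]ethyl}oxolan-2-ol (not isolated) | CC1(C)OC[C@@](C)(CC[C@H]2OC(O)C[C@@H]2C)O1 | intermediate
13 | (4S,5R)-4-methyl-5-{2-[(4R)-2,2,4-trimethyl-1,3-dioxolan-4-yl]ethyl}oxolan-2-one | CC1(C)OC[C@@](C)(CC[C@H]2OC(=O)C[C@@H]2C)O1 | intermediate
14 | furan-3-ylmethanol | OCc1ccoc1 | starting material
15 | tert-butyl(furan-3-ylmethoxy)dimethylsilane | CC(C)(C)[Si](C)(C)OCc1ccoc1 | intermediate
16 | tert-butyl[(2-lithiofuran-3-yl)methoxy]dimethylsilane (not isolated) | CC(C)(C)[Si](C)(C)OCc1ccoc1[Li] | intermediate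
17 | [2-(tert-butyldimethylsilyl)furan-3-yl]methanol | CC(C)(C)[Si](C)(C)c1occc1CO | intermediate
18 | lithium [2-(tert-butyldimethylsilyl)-4-lithiofuran-3-yl]methanolate (not isolated) | [Li]OCc1c([Si](C)(C)C(C)(C)C)occ1[Li] | intermediate
19 | (3S,4R)-1-[5-(tert-butyldimethylsilyl)-4-(hydroxymethyl)furan-3-yl]-4-hydroxy-3-methyl-6-[(4R)-2,2,4-trimethyl-1,3-dioxolan-4-yl]hexan-1-one | CC1(C)OC[C@@](C)(CC[C@@H](O)[C@@H](C)CC(=O)c2coc([Si](C)(C)C(C)(C)C)c2CO)O1 | intermediate
20 | (3S,4R)-1-Ar-4-[(tert-butyldimethylsilyl)oxy]-3-methyl-6-[(4R)-2,2,4-trimethyl-1,3-dioxolan-4-yl]hexan-1-one | CC1(C)OC[C@@](C)(CC[C@@H](O[Si](C)(C)C(C)(C)C)[C@@H](C)CC(=O)c2coc([Si](C)(C)C(C)(C)C)c2CO[Si](C)(C)C(C)(C)C)O1 | intermediate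
21 | (3S,4R,7R)-1-Ar-4-[(tert-butyldimethylsilyl)oxy]-7,8-dihydroxy-3,7-dimethyloctan-1-one | OC[C@](C)(O)CC[C@@H](O[Si](C)(C)C(C)(C)C)[C@@H](C)CC(=O)c1coc([Si](C)(C)C(C)(C)C)c1CO[Si](C)(C)C(C)(C)C | intermediate
22 | primary (C9) 4-methylbenzenesulfonate of 21 (not isolated) | Cc1ccc(cc1)S(=O)(=O)OC[C@](C)(O)CC[C@@H](O[Si](C)(C)C(C)(C)C)[C@@H](C)CC(=O)c1coc([Si](C)(C)C(C)(C)C)c1CO[Si](C)(C)C(C)(C)C | intermediate
23 | (3S,4R)-1-Ar-4-[(tert-butyldimethylsilyl)oxy]-3-methyl-6-[(2R)-2-methyloxiran-2-yl]hexan-1-one | C[C@]1(CO1)CC[C@@H](O[Si](C)(C)C(C)(C)C)[C@@H](C)CC(=O)c1coc([Si](C)(C)C(C)(C)C)c1CO[Si](C)(C)C(C)(C)C | intermediate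
24 | C9 thioacetate with free C10 hydroxyl, from 23 (not isolated) | CC(=O)SC[C@](C)(O)CC[C@@H](O[Si](C)(C)C(C)(C)C)[C@@H](C)CC(=O)c1coc([Si](C)(C)C(C)(C)C)c1CO[Si](C)(C)C(C)(C)C | intermediate
25 | (3S,4R,7R)-1-Ar-4-[(tert-butyldimethylsilyl)oxy]-7-hydroxy-3,7-dimethyl-8-(methyldisulfanyl)octan-1-one | CSSC[C@](C)(O)CC[C@@H](O[Si](C)(C)C(C)(C)C)[C@@H](C)CC(=O)c1coc([Si](C)(C)C(C)(C)C)c1CO[Si](C)(C)C(C)(C)C | intermediate
26 | (1R,3S,4R,7R)-1-Ar-4-[(tert-butyldimethylsilyl)oxy]-3,7-dimethyl-8-(methyldisulfanyl)octane-1,7-diol | CSSC[C@](C)(O)CC[C@@H](O[Si](C)(C)C(C)(C)C)[C@@H](C)C[C@@H](O)c1coc([Si](C)(C)C(C)(C)C)c1CO[Si](C)(C)C(C)(C)C | intermediate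
27 | 1,7-bis(triethylsilyl) ether of 26 (C6 and C10 oxygens) | CSSC[C@](C)(O[Si](CC)(CC)CC)CC[C@@H](O[Si](C)(C)C(C)(C)C)[C@@H](C)C[C@@H](O[Si](CC)(CC)CC)c1coc([Si](C)(C)C(C)(C)C)c1CO[Si](C)(C)C(C)(C)C | intermediate
28 | 2,5-endoperoxide of furan 27 (not isolated) | CSSC[C@](C)(O[Si](CC)(CC)CC)CC[C@@H](O[Si](C)(C)C(C)(C)C)[C@@H](C)C[C@@H](O[Si](CC)(CC)CC)C1=C(CO[Si](C)(C)C(C)(C)C)C2(OOC1O2)[Si](C)(C)C(C)(C)C | intermediate
29 | TBS ester of the (Z)-4-oxobut-2-enoic acid from 28, C8 aldehyde and C12 silyl ester (not isolated) | CSSC[C@](C)(O[Si](CC)(CC)CC)CC[C@@H](O[Si](C)(C)C(C)(C)C)[C@@H](C)C[C@@H](O[Si](CC)(CC)CC)/C(C=O)=C(\CO[Si](C)(C)C(C)(C)C)C(=O)O[Si](C)(C)C(C)(C)C | intermediate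
30 | γ-hydroxybutenolide (C8 hemiacetal, both epimers; C12 carbonyl; C13-OTBS, C6-OTES, C3-OTBS, C10-OTES, C9 methyl disulfide) | CSSC[C@](C)(O[Si](CC)(CC)CC)CC[C@@H](O[Si](C)(C)C(C)(C)C)[C@@H](C)C[C@@H](O[Si](CC)(CC)CC)C1=C(CO[Si](C)(C)C(C)(C)C)C(=O)OC1O | intermediate
31 | C9 thiol of 30 | SC[C@](C)(O[Si](CC)(CC)CC)CC[C@@H](O[Si](C)(C)C(C)(C)C)[C@@H](C)C[C@@H](O[Si](CC)(CC)CC)C1=C(CO[Si](C)(C)C(C)(C)C)C(=O)OC1O | intermediate
32 | (3R,4S,6R,10R) eleven-membered cyclic sulfide, sulfur bridging C8 and C9 (C8 epimers; C13-OTBS, C6-OTES, C3-OTBS, C10-OTES) | CC(C)(C)[Si](C)(C)OCC1=C2C(SC[C@](C)(O[Si](CC)(CC)CC)CC[C@@H](O[Si](C)(C)C(C)(C)C)[C@@H](C)C[C@H]2O[Si](CC)(CC)CC)OC1=O | intermediate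
33 | sulfoxide of 32 (not isolated) | CC(C)(C)[Si](C)(C)OCC1=C2C(S(=O)C[C@](C)(O[Si](CC)(CC)CC)CC[C@@H](O[Si](C)(C)C(C)(C)C)[C@@H](C)C[C@H]2O[Si](CC)(CC)CC)OC1=O | intermediate
34 | (3R,4S,6R,10R) eleven-membered cyclic sulfone (C8 epimers; same protecting groups as 32) | CC(C)(C)[Si](C)(C)OCC1=C2C(S(=O)(=O)C[C@](C)(O[Si](CC)(CC)CC)CC[C@@H](O[Si](C)(C)C(C)(C)C)[C@@H](C)C[C@H]2O[Si](CC)(CC)CC)OC1=O | intermediate
35 | 8-chloro derivative of sulfone 34 (not isolated) | CC(C)(C)[Si](C)(C)OCC1=C2C(Cl)(S(=O)(=O)C[C@](C)(O[Si](CC)(CC)CC)CC[C@@H](O[Si](C)(C)C(C)(C)C)[C@@H](C)C[C@H]2O[Si](CC)(CC)CC)OC1=O | intermediate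
36 | episulfone spanning C8 and C9 on the ten-membered ring (not isolated) | CC(C)(C)[Si](C)(C)OCC1=C2C3(OC1=O)C(S3(=O)=O)[C@](C)(O[Si](CC)(CC)CC)CC[C@@H](O[Si](C)(C)C(C)(C)C)[C@@H](C)C[C@H]2O[Si](CC)(CC)CC | intermediate
37 | (8E) isomer of 38 (not isolated) | CC(C)(C)[Si](C)(C)OCC1=C2/C(=C\[C@](C)(O[Si](CC)(CC)CC)CC[C@@H](O[Si](C)(C)C(C)(C)C)[C@@H](C)C[C@H]2O[Si](CC)(CC)CC)OC1=O | intermediate
38 | (3R,4S,6R,10R,8Z) ten-membered ylidene butenolide (C13-OTBS, C6-OTES, C3-OTBS, C10-OTES) | CC(C)(C)[Si](C)(C)OCC1=C2/C(=C/[C@](C)(O[Si](CC)(CC)CC)CC[C@@H](O[Si](C)(C)C(C)(C)C)[C@@H](C)C[C@H]2O[Si](CC)(CC)CC)OC1=O | intermediate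
39 | C6/C13 diol of 38 (C3-OTBS and C10-OTES retained) | OCC1=C2/C(=C/[C@](C)(O[Si](CC)(CC)CC)CC[C@@H](O[Si](C)(C)C(C)(C)C)[C@@H](C)C[C@H]2O)OC1=O | intermediate
40 | C13 acetate of 39 | CC(=O)OCC1=C2/C(=C/[C@](C)(O[Si](CC)(CC)CC)CC[C@@H](O[Si](C)(C)C(C)(C)C)[C@@H](C)C[C@H]2O)OC1=O | intermediate
41 | C13 acetate, C6 3-methylbut-2-enoate (C3-OTBS, C10-OTES) | CC(=O)OCC1=C2/C(=C/[C@](C)(O[Si](CC)(CC)CC)CC[C@@H](O[Si](C)(C)C(C)(C)C)[C@@H](C)C[C@H]2OC(=O)C=C(C)C)OC1=O | intermediate
42 | C3/C10 diol: C13 acetate, C6 3-methylbut-2-enoate, (3R)-hydroxyl | CC(=O)OCC1=C2/C(=C/[C@](C)(O)CC[C@@H](O)[C@@H](C)C[C@H]2OC(=O)C=C(C)C)OC1=O | intermediate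
43 | CNP0186726.1, (4S,6R,10R,8Z) | CC(=O)OCC1=C2/C(=C/[C@](C)(O)CCC(=O)[C@@H](C)C[C@H]2OC(=O)C=C(C)C)OC1=O | target

**Step count and risks**

Total: 25 steps. Longest linear sequence: 23 steps (steps 1–6 and 9–25, from (R)-linalool); steps 7–8 make the furan.

1. Step 20 (Proposed new method). What may go wrong: loss of the C10 silyloxy group from the C9 carbanion (β-elimination to a vinyl sulfone) before the episulfone closes; chlorination of the furanolate at C11 instead of C8; alkoxide attack on the lactone; an E/Z mixture that does not equilibrate to Z inside the ring.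
Fallback, using only established reaction types (vinylogous Mukaiyama aldol of a 2-silyloxyfuran and elimination to a γ-ylidene butenolide), from diol 21 back to 38. CBS reduction of 21 as in step 14 gives triol F1. TESOTf/2,6-lutidine gives tris(triethylsilyl) ether F2. Photooxygenation as in step 16 gives hydroxybutenolide F3. NaBH4 in MeOH at 0 °C, then acidification, gives butenolide F4 with C8 as CH2. Swern oxidation converts the primary triethylsilyl ether directly into aldehyde F5 (C9). Under high dilution, TBSOTf and iPr2NEt turn the butenolide into silyloxyfuran F6, which adds through C8 to the silyl-activated aldehyde to give the ten-membered silyl aldolate F7, and DBU then eliminates silanol to give 38. This closes the ten-membered ring directly by C–C bond formation and so pays the medium-ring penalty that the sulfur route avoids.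

2. Step 18. What may go wrong: intermolecular acetal formation (oligomers) outrunning ring closure; capture of the acyloxycarbenium ion by the C10 silyloxy oxygen to give a five-membered oxathiolane; acid-induced loss of the triethylsilyl ethers.
Fallback from 30 back to 32, with ring closure under kinetic control on a preformed leaving group instead of equilibrium acetalisation. Ac2O/pyridine converts 30 into γ-acetoxybutenolide F8. Phosphine reduction as in step 17 gives thiol F9. Slow addition of F9 to BF3·OEt2 in CH2Cl2 at −40 °C displaces acetate irreversibly and gives 32.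

3. Step 9. What may go wrong: deprotonation of the lactone α-CH2 by the basic dianion, a second addition to the ketone, and ring-chain mixtures that silylate unevenly in step 10.
Fallback from 13 back to 20. N,O-dimethylhydroxylamine hydrochloride and i-PrMgCl (THF, −20 °C) open the lactone to hydroxy Weinreb amide F10. TBSOTf/2,6-lutidine gives silyl ether F11. Dianion 18 adds to the amide to give ketone F12 with the C13 hydroxyl free, and TBSCl/imidazole gives 20.

**Further compounds**

F1 | step 20 | (1R,3S,4R,7R)-1-Ar-4-[(tert-butyldimethylsilyl)oxy]-3,7-dimethyloctane-1,7,8-triol | OC[C@](C)(O)CC[C@@H](O[Si](C)(C)C(C)(C)C)[C@@H](C)C[C@@H](O)c1coc([Si](C)(C)C(C)(C)C)c1CO[Si](C)(C)C(C)(C)C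
F2 | step 20 | 1,7,8-tris(triethylsilyl) ether of F1 | CC[Si](CC)(CC)OC[C@](C)(O[Si](CC)(CC)CC)CC[C@@H](O[Si](C)(C)C(C)(C)C)[C@@H](C)C[C@@H](O[Si](CC)(CC)CC)c1coc([Si](C)(C)C(C)(C)C)c1CO[Si](C)(C)C(C)(C)C
F3 | step 20 | γ-hydroxybutenolide from F2 (C8 hemiacetal, C9-OTES) | CC[Si](CC)(CC)OC[C@](C)(O[Si](CC)(CC)CC)CC[C@@H](O[Si](C)(C)C(C)(C)C)[C@@H](C)C[C@@H](O[Si](CC)(CC)CC)C1=C(CO[Si](C)(C)C(C)(C)C)C(=O)OC1O
F4 | step 20 | butenolide from F3 (C8 as CH2) | CC[Si](CC)(CC)OC[C@](C)(O[Si](CC)(CC)CC)CC[C@@H](O[Si](C)(C)C(C)(C)C)[C@@H](C)C[C@@H](O[Si](CC)(CC)CC)C1=C(CO[Si](C)(C)C(C)(C)C)C(=O)OC1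
F5 | step 20 | C9 aldehyde of butenolide F4 | O=C[C@](C)(O[Si](CC)(CC)CC)CC[C@@H](O[Si](C)(C)C(C)(C)C)[C@@H](C)C[C@@H](O[Si](CC)(CC)CC)C1=C(CO[Si](C)(C)C(C)(C)C)C(=O)OC1
F6 | step 20 | 2-(tert-butyldimethylsilyloxy)furan from F5 (formed in the flask) | O=C[C@](C)(O[Si](CC)(CC)CC)CC[C@@H](O[Si](C)(C)C(C)(C)C)[C@@H](C)C[C@@H](O[Si](CC)(CC)CC)c1coc(O[Si](C)(C)C(C)(C)C)c1CO[Si](C)(C)C(C)(C)C
F7 | step 20 | ten-membered C9 silyl aldolate (C8–C9 bond, C9-OTBS; formed in the flask) | CC(C)(C)[Si](C)(C)OCC1=C2C(OC1=O)C(O[Si](C)(C)C(C)(C)C)[C@](C)(O[Si](CC)(CC)CC)CC[C@@H](O[Si](C)(C)C(C)(C)C)[C@@H](C)C[C@H]2O[Si](CC)(CC)CC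
F8 | step 18 | γ-acetoxybutenolide from 30 (C9 methyl disulfide) | CSSC[C@](C)(O[Si](CC)(CC)CC)CC[C@@H](O[Si](C)(C)C(C)(C)C)[C@@H](C)C[C@@H](O[Si](CC)(CC)CC)C1=C(CO[Si](C)(C)C(C)(C)C)C(=O)OC1OC(C)=O
F9 | step 18 | C9 thiol of γ-acetoxybutenolide F8 | SC[C@](C)(O[Si](CC)(CC)CC)CC[C@@H](O[Si](C)(C)C(C)(C)C)[C@@H](C)C[C@@H](O[Si](CC)(CC)CC)C1=C(CO[Si](C)(C)C(C)(C)C)C(=O)OC1OC(C)=O
F10 | step 9 | (3S,4R)-4-hydroxy-N-methoxy-N,3-dimethyl-6-[(4R)-2,2,4-trimethyl-1,3-dioxolan-4-yl]hexanamide | CC1(C)OC[C@@](C)(CC[C@@H](O)[C@@H](C)CC(=O)N(C)OC)O1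
F11 | step 9 | TBS ether of F10 | CC1(C)OC[C@@](C)(CC[C@@H](O[Si](C)(C)C(C)(C)C)[C@@H](C)CC(=O)N(C)OC)O1
F12 | step 9 | (3S,4R)-1-[5-(tert-butyldimethylsilyl)-4-(hydroxymethyl)furan-3-yl]-4-[(tert-butyldimethylsilyl)oxy]-3-methyl-6-[(4R)-2,2,4-trimethyl-1,3-dioxolan-4-yl]hexan-1-one | CC1(C)OC[C@@](C)(CC[C@@H](O[Si](C)(C)C(C)(C)C)[C@@H](C)CC(=O)c2coc([Si](C)(C)C(C)(C)C)c2CO)O1
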